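**Retrosynthetic overview**

- The target is 5,7,3'-trihydroxy-4'-methoxy-8,5'-diprenylflavone (20); the last step removes three MOM ethers from flavone 19.
- The strategy rests on the C4 carbonyl carbon of ring C (O1, C2, C3, C4, C4a, C8a). It is bonded only to C4a of ring A and to C3 of the C2–C3 unit that carries ring B, so it is a one-carbon unit that carbon monoxide can supply.
- Ring C is therefore cut at C4a–C4, C4–C3 and O1–C2, giving ring A iodophenol 8, CO (16) and ring B arylacetylene 15.
- 8 comes from phloroglucinol: bis-MOM ether, iodination next to the free hydroxyl, tertiary propargyl ether, semi-hydrogenation, aromatic Claisen shift to the only free ortho carbon. 15 comes from 5-bromovanillin: demethylation, selective 4-O-methylation, MOM ether, Stille prenylation, Ohira–Bestmann alkynylation.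
- Ring order: rings A and B are bought as arenes; ring C is the only ring formed, in step 11.

Key step: step 11

Remark on the chemistry: the target has no stereocentre and both alkenes are prenyl units with two identical methyl groups, so a configuration has to be named only for the transient enaminone 18.

**Step 1**
Reactants: 1 phloroglucinol
Product: 2 3,5-bis(methoxymethoxy)phenol
Conditions: MOMCl (2.1 equiv), i-Pr2NEt (2.5 equiv), DMF, 0 °C to rt; chromatography
Reagents that add atoms: chloromethyl methyl ether, COCCl
Why: Statistical O-alkylation (Williamson-type acetal ether formation) of a triol with three equivalent hydroxyls should give the bis-ether as the main component of a separable mono/bis/tris mixture, and the hard electrophile favours O- over C-alkylation.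

**Step 2**
Reactants: 2 3,5-bis(methoxymethoxy)phenol
Product: 3 2-iodo-3,5-bis(methoxymethoxy)phenol
Conditions: NIS (1.0 equiv), DMF, −20 to 0 °C, dark
Reagents that add atoms: N-iodosuccinimide, O=C1CCC(=O)N1I
Why: Electrophilic aromatic iodination of a 3,5-dialkoxyphenol with NIS is known to favour the carbon ortho to the free hydroxyl, because the carbon between the two MOM ethers is the more crowded site; the two ortho carbons of 2 are equivalent, and the neutral conditions spare the MOM acetals.

**Step 3**
Reactants: 3 2-iodo-3,5-bis(methoxymethoxy)phenol; 4 3-chloro-3-methylbut-1-yne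
Product: 5 2-iodo-1,5-bis(methoxymethoxy)-3-[(2-methylbut-3-yn-2-yl)oxy]benzene
Conditions: 4 (1.5 equiv), DBU (1.6 equiv), CuCl2·2H2O (1 mol %), MeCN, 0 °C to rt
Reagents that add atoms: 3-chloro-3-methylbut-1-yne (4), C#CC(C)(C)Cl
Why: Copper-catalysed O-propargylation of a phenol with a tertiary propargylic chloride (via a copper allenylidene-type electrophile) is a standard way to tertiary aryl propargyl ethers and runs too cold for the aryl iodide to couple.

**Step 4**
Reactants: 5 2-iodo-1,5-bis(methoxymethoxy)-3-[(2-methylbut-3-yn-2-yl)oxy]benzene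
Product: 6 2-iodo-1,5-bis(methoxymethoxy)-3-[(2-methylbut-3-en-2-yl)oxy]benzene
Conditions: H2 (1 atm), Pd/CaCO3 poisoned with Pb(OAc)2, quinoline, EtOAc, rt; stopped after one equivalent of H2
Reagents that add atoms: none
Why: Lindlar semi-hydrogenation of a terminal alkyne should stop at the alkene on the lead- and quinoline-poisoned palladium surface, which is too inactive to cleave the hindered aryl C–I bond quickly.

**Step 5**
Reactants: 6 2-iodo-1,5-bis(methoxymethoxy)-3-[(2-methylbut-3-en-2-yl)oxy]benzene
Product: 8 2-iodo-3,5-bis(methoxymethoxy)-6-(3-methylbut-2-en-1-yl)phenol, via ortho-dienone 7 (not isolated)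
Conditions: N,N-diethylaniline, 120–140 °C, argon
Reagents that add atoms: none
Why: Aromatic Claisen rearrangement of a 1,1-dimethylallyl aryl ether delivers a prenyl group to the ortho carbon; one ortho carbon carries iodine, so only the other can rearomatise by tautomerisation of dienone 7, and the basic solvent suppresses acid-induced chroman formation.

**Step 6**
Reactants: 9 5-bromovanillin
Product: 10 3-bromo-4,5-dihydroxybenzaldehyde
Conditions: AlCl3 (1.1 equiv), pyridine (4.4 equiv), CH2Cl2, reflux; then 2 M aq. HCl
Reagents that add atoms: none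
Why: Aluminium-chelate-assisted demethylation of an o-hydroxyanisole: the aluminium phenoxide activates the neighbouring methyl ether towards nucleophilic attack by pyridine, and the aldehyde and bromide are untouched.

**Step 7**
Reactants: 10 3-bromo-4,5-dihydroxybenzaldehyde
Product: 11 3-bromo-5-hydroxy-4-methoxybenzaldehyde
Conditions: MeI (1.1 equiv), Li2CO3 (1.2 equiv), DMF, 40 °C
Reagents that add atoms: iodomethane, CI
Why: Selective Williamson O-methylation: the 4-hydroxyl, para to the aldehyde and ortho to bromine, is the more acidic one, so the weak base forms and methylates only that phenoxide.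

**Step 8**
Reactants: 11 3-bromo-5-hydroxy-4-methoxybenzaldehyde
Product: 12 3-bromo-4-methoxy-5-(methoxymethoxy)benzaldehyde
Conditions: MOMCl (1.3 equiv), i-Pr2NEt, CH2Cl2, 0 °C to rt
Reagents that add atoms: chloromethyl methyl ether, COCCl
Why: Routine MOM protection of the remaining phenol, chosen so that all three protecting groups of the flavone fall in one final operation.

**Step 9**
Reactants: 12 3-bromo-4-methoxy-5-(methoxymethoxy)benzaldehyde; 13 tributyl(3-methylbut-2-en-1-yl)stannane
Product: 14 4-methoxy-3-(methoxymethoxy)-5-(3-methylbut-2-en-1-yl)benzaldehyde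
Conditions: 13 (1.3 equiv), Pd(PPh3)4 (5 mol %), DMF, 100 °C, argon
Reagents that add atoms: tributyl(3-methylbut-2-en-1-yl)stannane (13), CCCC[Sn](CCCC)(CCCC)CC=C(C)C
Why: Stille cross-coupling of an aryl bromide with prenyltributylstannane under phosphine-rich zerovalent palladium is known to transfer the linear prenyl group predominantly, and the phosphine excess disfavours allyl addition to the aldehyde.

**Step 10**
Reactants: 14 4-methoxy-3-(methoxymethoxy)-5-(3-methylbut-2-en-1-yl)benzaldehyde
Product: 15 5-ethynyl-2-methoxy-1-(methoxymethoxy)-3-(3-methylbut-2-en-1-yl)benzene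
Conditions: dimethyl (1-diazo-2-oxopropyl)phosphonate (1.3 equiv), K2CO3 (2 equiv), MeOH, 0 °C to rt
Reagents that add atoms: dimethyl (1-diazo-2-oxopropyl)phosphonate, COP(=O)(OC)C(=[N+]=[N-])C(C)=O
Why: Ohira–Bestmann (Seyferth–Gilbert) homologation converts the aryl aldehyde into the terminal alkyne in one mildly basic step that leaves the MOM ether and the prenyl group alone.

**Step 11**
Reactants: 8 2-iodo-3,5-bis(methoxymethoxy)-6-(3-methylbut-2-en-1-yl)phenol; 15 5-ethynyl-2-methoxy-1-(methoxymethoxy)-3-(3-methylbut-2-en-1-yl)benzene; 16 carbon monoxide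
Product: 19 2-[4-methoxy-3-(methoxymethoxy)-5-(3-methylbut-2-en-1-yl)phenyl]-5,7-bis(methoxymethoxy)-8-(3-methylbut-2-en-1-yl)-4H-chromen-4-one, via hydroxyaryl ynone 17 (not isolated), via diethylamino enone 18 (not isolated)
Conditions: 15 (1.3 equiv), CO (20 bar), PdCl2(PPh3)2 (5 mol %), Et2NH (solvent), 120 °C, autoclave
Reagents that add atoms: carbon monoxide (16), [C-]#[O+]
Why: Zerovalent palladium, formed in situ from PdCl2(PPh3)2, should insert into the C4a–I bond of 8; CO insertion gives the aroylpalladium iodide, and amine-assisted transfer of the acetylide of 15 with reductive elimination forms C4a–C4 and C4–C3 in ynone 17. Diethylamine then adds to 17 to give the β-amino enone 18, and the C8a phenoxide attacks C2 and expels the amine, which forms O1–C2 and closes ring C in a net 6-endo mode. The closest known reaction type is the palladium-catalysed carbonylative annulation of o-iodophenols with terminal arylacetylenes in a secondary amine to give flavones. No stereocentre is formed. Three selectivities are needed: carbonylative over direct alkynylation, secured by the CO pressure and the absence of copper; 6-endo (flavone) over 5-exo (aurone) closure, secured by the amine relay through 18; and 8-prenyl over 6-prenyl placement, secured because the only free hydroxyl of 8 is the one flanked by iodine and the prenyl group while the C5 and C7 oxygens are MOM ethers. The basic, reducing medium should leave the MOM ethers and both trisubstituted alkenes untouched.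

**Step 12**
Reactants: 19 2-[4-methoxy-3-(methoxymethoxy)-5-(3-methylbut-2-en-1-yl)phenyl]-5,7-bis(methoxymethoxy)-8-(3-methylbut-2-en-1-yl)-4H-chromen-4-one
Product: 20 5,7-dihydroxy-2-[3-hydroxy-4-methoxy-5-(3-methylbut-2-en-1-yl)phenyl]-8-(3-methylbut-2-en-1-yl)-4H-chromen-4-one
Conditions: conc. aq. HCl (a few equiv), MeOH/THF, 40 °C, monitored closely
Reagents that add atoms: none
Why: Acid-catalysed acetal cleavage removes all three MOM groups, with methanol trapping the methoxymethyl cation; dilute acid at mild temperature is used so that the 7-hydroxyl does not add to the neighbouring 8-prenyl alkene, and the aryl methyl ether is stable.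

**Compound list**

1 | phloroglucinol (benzene-1,3,5-triol) | Oc1cc(O)cc(O)c1 | starting material
2 | 3,5-bis(methoxymethoxy)phenol | Oc1cc(OCOC)cc(OCOC)c1 | intermediate
3 | 2-iodo-3,5-bis(methoxymethoxy)phenol | Oc1cc(OCOC)cc(OCOC)c1I | intermediate
4 | 3-chloro-3-methylbut-1-yne | C#CC(C)(C)Cl | starting material
5 | 2-iodo-1,5-bis(methoxymethoxy)-3-[(2-methylbut-3-yn-2-yl)oxy]benzene | C#CC(C)(C)Oc1cc(OCOC)cc(OCOC)c1I | intermediate
6 | 2-iodo-1,5-bis(methoxymethoxy)-3-[(2-methylbut-3-en-2-yl)oxy]benzene | C=CC(C)(C)Oc1cc(OCOC)cc(OCOC)c1I | intermediate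
7 | 2-iodo-3,5-bis(methoxymethoxy)-6-(3-methylbut-2-en-1-yl)cyclohexa-2,4-dien-1-one (racemic, transient) | O=C1C(I)=C(OCOC)C=C(OCOC)C1CC=C(C)C | intermediate (not isolated)
8 | 2-iodo-3,5-bis(methoxymethoxy)-6-(3-methylbut-2-en-1-yl)phenol | Oc1c(I)c(OCOC)cc(OCOC)c1CC=C(C)C | intermediate
9 | 5-bromovanillin (3-bromo-4-hydroxy-5-methoxybenzaldehyde) | COc1cc(C=O)cc(Br)c1O | starting material
10 | 3-bromo-4,5-dihydroxybenzaldehyde | Oc1cc(C=O)cc(Br)c1O | intermediate
11 | 3-bromo-5-hydroxy-4-methoxybenzaldehyde | COc1c(O)cc(C=O)cc1Br | intermediate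
12 | 3-bromo-4-methoxy-5-(methoxymethoxy)benzaldehyde | COCOc1cc(C=O)cc(Br)c1OC | intermediate
13 | tributyl(3-methylbut-2-en-1-yl)stannane | CCCC[Sn](CCCC)(CCCC)CC=C(C)C | starting material
14 | 4-methoxy-3-(methoxymethoxy)-5-(3-methylbut-2-en-1-yl)benzaldehyde | COCOc1cc(C=O)cc(CC=C(C)C)c1OC | intermediate
15 | 5-ethynyl-2-methoxy-1-(methoxymethoxy)-3-(3-methylbut-2-en-1-yl)benzene | C#Cc1cc(OCOC)c(OC)c(CC=C(C)C)c1 | intermediate
16 | carbon monoxide | [C-]#[O+] | starting material
17 | 1-[2-hydroxy-4,6-bis(methoxymethoxy)-3-(3-methylbut-2-en-1-yl)phenyl]-3-[4-methoxy-3-(methoxymethoxy)-5-(3-methylbut-2-en-1-yl)phenyl]prop-2-yn-1-one | O=C(C#Cc1cc(OCOC)c(OC)c(CC=C(C)C)c1)c1c(O)c(CC=C(C)C)c(OCOC)cc1OCOC | intermediate (not isolated)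
18 | (E)-3-(diethylamino)-1-[2-hydroxy-4,6-bis(methoxymethoxy)-3-(3-methylbut-2-en-1-yl)phenyl]-3-[4-methoxy-3-(methoxymethoxy)-5-(3-methylbut-2-en-1-yl)phenyl]prop-2-en-1-one | O=C(/C=C(/N(CC)CC)c1cc(OCOC)c(OC)c(CC=C(C)C)c1)c1c(O)c(CC=C(C)C)c(OCOC)cc1OCOC | intermediate (not isolated)
19 | 2-[4-methoxy-3-(methoxymethoxy)-5-(3-methylbut-2-en-1-yl)phenyl]-5,7-bis(methoxymethoxy)-8-(3-methylbut-2-en-1-yl)-4H-chromen-4-one | COCOc1cc(-c2cc(=O)c3c(OCOC)cc(OCOC)c(CC=C(C)C)c3o2)cc(CC=C(C)C)c1OC | intermediate
20 | 5,7-dihydroxy-2-[3-hydroxy-4-methoxy-5-(3-methylbut-2-en-1-yl)phenyl]-8-(3-methylbut-2-en-1-yl)-4H-chromen-4-one | COc1c(O)cc(-c2cc(=O)c3c(O)cc(O)c(CC=C(C)C)c3o2)cc1CC=C(C)C | target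

**Step count**

Total: 12 steps. Longest linear sequence: 7 steps (steps 1–5, 11, 12; the branch through steps 6–10, 11, 12 is equally long).

**Steps most likely to fail**

1. Step 11. Oxidative addition at the electron-rich C4a–I bond, which has two ortho substituents, may be slow. Direct alkynylation without CO uptake, followed by cyclisation to a 2-arylbenzofuran, could then compete, as could 5-exo closure of the ynone or reductive loss of iodine.
Fallback: this sets out from 15 and 8 and builds the C4a–C4 bond by carbanion acylation instead of carbonylation. Alkyne 15 would be deprotonated with n-BuLi in THF at −78 °C and acylated with N-methoxy-N-methylcarbamoyl chloride to give N-methoxy-N-methyl-3-[4-methoxy-3-(methoxymethoxy)-5-(3-methylbut-2-en-1-yl)phenyl]prop-2-ynamide F1. Iodophenol 8 would be converted into its lithium phenoxide–aryllithium dianion (MeLi, 1 equiv, then t-BuLi, 2 equiv, THF, −78 °C) and added to F1. The chelated tetrahedral adduct should collapse on work-up to ynone 17, here isolated, which returns to the route when Et2NH in EtOH closes it to 19.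

2. Step 2. Iodination may occur in part at the carbon para to the hydroxyl, between the two MOM ethers, or twice, and the isomers may be hard to separate.
Fallback: this sets out from 1 and makes the halogenation independent of positional choice. Phloroglucinol 1, whose three ring carbons are equivalent, would be mono-iodinated with I2 and NaHCO3 in THF/H2O at 0 °C to give 2-iodobenzene-1,3,5-triol F2. Treatment with MOMCl (2 equiv) and i-Pr2NEt would then cap the para hydroxyl and one of the two equivalent ortho hydroxyls. After chromatographic removal of the isomer with the free para hydroxyl, this returns to the route at 3.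

3. Step 4. The palladium surface may cleave the aryl C–I bond by hydrogenolysis or reduce the alkene further to the saturated tertiary ether.
Fallback: this sets out from 5 and avoids hydrogen and palladium. Hydroboration of the terminal alkyne with dicyclohexylborane in THF at 0 °C would give (E)-dicyclohexyl{3-[2-iodo-3,5-bis(methoxymethoxy)phenoxy]-3-methylbut-1-en-1-yl}borane F3. Protonolysis of the alkenyl C–B bond with acetic acid at rt would then return to the route at 6.

**Further compounds**

F1 | step 11 | N-methoxy-N-methyl-3-[4-methoxy-3-(methoxymethoxy)-5-(3-methylbut-2-en-1-yl)phenyl]prop-2-ynamide | CON(C)C(=O)C#Cc1cc(OCOC)c(OC)c(CC=C(C)C)c1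
F2 | step 2 | 2-iodobenzene-1,3,5-triol | Oc1cc(O)c(I)c(O)c1
F3 | step 4 | (E)-dicyclohexyl{3-[2-iodo-3,5-bis(methoxymethoxy)phenoxy]-3-methylbut-1-en-1-yl}borane | CC(C)(/C=C/B(C1CCCCC1)C1CCCCC1)Oc1cc(OCOC)cc(OCOC)c1I
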